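The readings stem from a simulated flask for substances that don't exist, noise included.

Late in a run a flask may be counted rather than timed: that is the first chemist's view.

| flask | starting material | reagent | remark | time |
|---|---|---|---|---|
| north | 0.48 M | 0.48 M | run made earlier |  |
| Tuesday's | 0.32 M | 0.480 M |  | 3.0 min |
| Thursday's | 0.32 M | 1.28 M |  | 3.0 min |

north run (percent of the starting material charged)

| time / s | double product / % | single product / % |
|---|---|---|
| 10.0 | 1.3 | 23.3 |
| 15.0 | 2.3 | 22.4 |
| 30.0 | 3.3 | 16.0 |
| 50.0 | 5.2 | 5.4 |
| 60.0 | 6.0 | 1.9 |
| 80.0 | 6.3 | 0.8 |
| 120 | 8.7 | 0.9 |

(standard deviation of a reading: 0.5 percentage points)

- the analysis behind the earlier runs scatters by 0.5 percentage points, standard deviation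
- a reading or a percentage of single product counts all its forms, free or not

1. which of these holds the largest part of the starting material at the end of Tuesday's (starting material / other mono adduct / double product / single product)
2. which of these holds the largest part of the starting material at the end of Thursday's (starting material / other mono adduct / double product / single product)
3. double product at the end of Thursday's, in percent of the starting material charged

Starting material is charged in the smaller amount in both new flasks, 0.32 M against 0.480 M and 1.28 M, so it is the limiting reagent. One reagent goes with each starting material into a mono adduct, and double product needs a further one. Tuesday's therefore has 50.0 % of spare reagent, the reagent charged beyond one per starting material, in percent of the starting material charged, and Thursday's has 300 %. So the first chemist expects Tuesday's double product to end at 50.0 % and Thursday's near 100 %, since Thursday's spare reagent is more than the charge can use.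

The second chemist answers that a count has no clock. In the north run double product read 3.3 % at 30.0 s. Guessing that half of the charge then stood as mono adduct and half of the reagent was left, that reading gives a second addition of 0.00917 M⁻¹ s⁻¹. Spare reagent, taken as a concentration, makes this step pseudo-first-order, and over 3.0 min it gives 23.2 % of double product on Tuesday's and 79.5 % on Thursday's. I commit to these numbers: Tuesday's double product stays below its count, which leaves other mono adduct ahead, and Thursday's double product leads.

The forecast reckons with a rate over time, as the second chemist does, and gives other mono adduct for Tuesday's, double product for Thursday's and 88 % of double product, adding “Possible retention of single product lowers the estimate somewhat”.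

The simulation gives other mono adduct on Tuesday's, at 48.6 % against 30.7 % of double product, and double product on Thursday's, at 78.9 %.

    starting material + reagent ⇌ single product (K = 4.10 M⁻¹, k = 0.270 M⁻¹ s⁻¹)
    single product → over-reaction product (k = 0.0440 s⁻¹)
    crystals ⇌ single product, rate k3*(cs3 - [single product]) while solid is left; crystals form when [single product] > cs3 (solubility = 34.0 mM, k = 1.50 s⁻¹)
    starting material + reagent → other mono adduct (k = 0.400 M⁻¹ s⁻¹)
    reagent + other mono adduct → double product (k = 0.0270 M⁻¹ s⁻¹)
    reagent + single product → double product (k = 0.0120 M⁻¹ s⁻¹)

On Thursday's the addition giving other mono adduct had 96 % of its turnover done by 0.600 min, and the step to over-reaction product had 99.9 % done by 1.50 min, when over-reaction product stood at 18.8 %. Other mono adduct went on to double product with 57.9 % of the reagent charged still there at 1.50 min, and at 30.0 min double product stood at 81.1 % beside 18.9 % of over-reaction product. The count belongs to Tuesday's at 30.0 min: double product 49.8 % against spare reagent 50.0 %, with 0.130 % of the reagent left. In the neighbour with 0.51 M of reagent, spare reagent is 59.4 %, and at 3.00 min double product stands lower, at 35.1 %, behind other mono adduct at 44.3 %.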